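Locants: unprimed = keto unit (C1 ketal carbon, C4 carbonyl, C8 the aryl carbon bonded to C1′); primed = carbinol unit (C1′ quaternary carbon, C4′ carbinol, C8′ aryl ether carbon).
Enabling feature: the lower arene carries adjacent C8′–O and C8a′–C1′ bonds, and the 1,3-dioxin ring C1–O–C8′–C8a′–C1′–O is the formal [4+2] adduct of an ortho-quinone methide (O=C8′–C8a′=C1′) with the C1 carbonyl; that quinone methide is itself the ring-opened [2+2] adduct of a C8′–C8a′ aryne and a C1′ ketone.
Retrosynthesis: remove both oxiranes, then cut C1′–C8a′, C8′–O, C1–O(C8′) and C1′–O(bridge) together, back to a 1,4-naphthoquinone whose C8 acyl group is joined through a cis C2′=C3′ alkene and the C4′ silyloxy carbon to a 2-silylaryl triflate; then cut C1′–C2′ (acetylide plus Weinreb amide) and C3′–C4′ (alkynylation of an aryl aldehyde).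
Forward: the upper arene (from 5,8-dimethoxy-1-tetralone) and the lower arene (from 4-chlororesorcinol) are made separately and joined through ethynyltrimethylsilane as C2′–C3′; one fluoride-triggered cascade then closes the lower carbocycle, the five-membered ring and the dioxin ring, and the two oxiranes come last.
Stereochemistry: C4′ from a catalytic asymmetric alkynylation; C1′ and C1 relayed from C4′ in the cascade; C2/C3 and C2′/C3′ from substrate-controlled epoxidations (anti to the C1 aryloxy bridge, anti to the C4′ silyloxy group).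

Key step: step 16

Remark: the (R,R)-ProPhenol–zinc catalyst is assumed to deliver the alkynyl group to the Re face of aldehyde 16, as in its other alkynylations; should the opposite sense hold, the (S,S) ligand is used and nothing else changes.

Step 1
Reactants: 1 5,8-dimethoxy-3,4-dihydronaphthalen-1(2H)-one
Product: 3 5,8-dimethoxynaphthalen-1-ol, via 2-bromo ketone 2 (not isolated)
Conditions: PhNMe3Br3, THF, 0 °C; then Li2CO3, LiBr, DMF, 120 °C
Reagents that add atoms: none
Why: α-bromination of the ketone and base-induced dehydrobromination give the 2,3-enone, which tautomerises to the naphthol, the standard aromatisation of a 1-tetralone.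

Step 2
Reactants: 3 5,8-dimethoxynaphthalen-1-ol
Product: 4 4-bromo-5,8-dimethoxynaphthalen-1-ol
Conditions: NBS, MeCN, −20 to 0 °C
Reagents that add atoms: N-bromosuccinimide, O=C1CCC(=O)N1Br
Why: electrophilic aromatic bromination of a 1-naphthol goes to the free para position C4, and a peri methoxy group does not block it, as the C4 bromination of 1,5-dimethoxynaphthalene shows.

Step 3
Reactants: 4 4-bromo-5,8-dimethoxynaphthalen-1-ol
Product: 5 4-bromo-2-chloro-5,8-dimethoxynaphthalen-1-ol
Conditions: SO2Cl2, 2,2,6,6-tetramethylpiperidine (cat.), toluene, 0 to 23 °C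
Reagents that add atoms: sulfuryl chloride, O=S(=O)(Cl)Cl
Why: amine-catalysed ortho-chlorination of a phenol; with C4 blocked, C2 is the only position still activated by the free hydroxyl.

Step 4
Reactants: 5 4-bromo-2-chloro-5,8-dimethoxynaphthalen-1-ol
Product: 6 4-bromo-2-chloro-5,8-dimethoxy-1-(methoxymethoxy)naphthalene
Conditions: NaH, MeOCH2Cl, DMF, 0 °C
Reagents that add atoms: chloromethyl methyl ether, COCCl
Why: Williamson-type O-alkylation of the sodium naphtholate, chosen over amine bases because the hydroxyl is flanked by chlorine and hydrogen-bonded to the peri methoxy group.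

Step 5
Reactants: 6 4-bromo-2-chloro-5,8-dimethoxy-1-(methoxymethoxy)naphthalene
Product: 8 3-chloro-N,5,8-trimethoxy-4-(methoxymethoxy)-N-methylnaphthalene-1-carboxamide, via aryllithium 7 (not isolated)
Conditions: n-BuLi, THF, −78 °C; then ClC(O)N(OMe)Me, −78 to 0 °C
Reagents that add atoms: N-methoxy-N-methylcarbamoyl chloride, CON(C)C(Cl)=O
Why: bromine–lithium exchange is much faster than any reaction at the aryl chloride, and acylation of the aryllithium by the carbamoyl chloride stops at the Weinreb amide.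

Step 6
Reactants: 9 4-chlorobenzene-1,3-diol
Product: 10 4-bromo-6-chlorobenzene-1,3-diol
Conditions: NBS, MeCN, 0 °C
Reagents that add atoms: N-bromosuccinimide, O=C1CCC(=O)N1Br
Why: electrophilic bromination of a resorcinol goes to C6 (para to one hydroxyl, ortho to the other) in preference to the hindered C2 between the hydroxyls.

Step 7
Reactants: 10 4-bromo-6-chlorobenzene-1,3-diol
Product: 14 4-chloro-5-hydroxy-2-(trimethylsilyl)phenyl trifluoromethanesulfonate, via bis(trimethylsilyl) ether 11 (not isolated), via lithium phenoxide 12 (not isolated), via silyl ether triflate 13 (not isolated)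
Conditions: (Me3Si)2NH, THF, 70 °C, then evaporation; n-BuLi, THF, −78 °C; Tf2O, −78 to 0 °C; aqueous NaHCO3 work-up
Reagents that add atoms: hexamethyldisilazane, C[Si](C)(C)N[Si](C)(C)C; trifluoromethanesulfonic anhydride, O=S(=O)(OS(=O)(=O)C(F)(F)F)C(F)(F)F
Why: retro-Brook route to a 2-silylaryl triflate, in which bromine–lithium exchange places the anion next to one silyloxy group only, 1,3 O-to-C silyl migration gives a single phenoxide that alone is triflated, and the untouched aryl silyl ether is hydrolysed on work-up, so the two oxygens are differentiated without a protecting-group step.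

Step 8
Reactants: 14 4-chloro-5-hydroxy-2-(trimethylsilyl)phenyl trifluoromethanesulfonate
Product: 15 4-chloro-2-formyl-3-hydroxy-6-(trimethylsilyl)phenyl trifluoromethanesulfonate
Conditions: MgCl2, Et3N, (CH2O)n, MeCN, 70 °C
Reagents that add atoms: paraformaldehyde (formaldehyde), C=O
Why: magnesium-mediated ortho-formylation of a phenol (Casnati–Skattebøl) is ortho-specific, the other ortho position carries chlorine, and the fluoride-free, weakly basic medium should leave the silyl triflate intact.

Step 9
Reactants: 15 4-chloro-2-formyl-3-hydroxy-6-(trimethylsilyl)phenyl trifluoromethanesulfonate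
Product: 16 4-chloro-2-formyl-3-(methoxymethoxy)-6-(trimethylsilyl)phenyl trifluoromethanesulfonate
Conditions: MeOCH2Cl, i-Pr2NEt, CH2Cl2, 0 to 23 °C
Reagents that add atoms: chloromethyl methyl ether, COCCl
Why: standard O-alkylation of a salicylaldehyde hydroxyl with an amine base, which touches neither the aldehyde nor the silyl triflate.

Step 10
Reactants: 16 4-chloro-2-formyl-3-(methoxymethoxy)-6-(trimethylsilyl)phenyl trifluoromethanesulfonate; 17 ethynyltrimethylsilane
Product: 18 4-chloro-2-[(1S)-1-hydroxy-3-(trimethylsilyl)prop-2-yn-1-yl]-3-(methoxymethoxy)-6-(trimethylsilyl)phenyl trifluoromethanesulfonate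
Conditions: (R,R)-ProPhenol (20 mol %), Me2Zn, Ph3PO (40 mol %), toluene, 4 °C
Reagents that add atoms: none
Why: zinc–ProPhenol catalysed enantioselective alkynylation of an aromatic aldehyde, in which the dinuclear zinc alkoxide delivers the alkynyl group to the Re face and so sets C4′ (S here because the silylalkynyl group outranks the aryl group).

Step 11
Reactants: 18 the (S)-propargylic alcohol
Product: 19 4-chloro-2-[(1S)-1-(tert-butyldimethylsilyloxy)-3-(trimethylsilyl)prop-2-yn-1-yl]-3-(methoxymethoxy)-6-(trimethylsilyl)phenyl trifluoromethanesulfonate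
Conditions: t-BuMe2SiOTf, 2,6-lutidine, CH2Cl2, −78 to 0 °C
Reagents that add atoms: tert-butyldimethylsilyl trifluoromethanesulfonate, CC(C)(C)[Si](C)(C)OS(=O)(=O)C(F)(F)F
Why: silylation of a hindered secondary alcohol with the silyl triflate and a hindered pyridine base; the bulky ether later shields one face of the lower ring.

Step 12
Reactants: 19 the silyl ether
Product: 20 4-chloro-2-[(1R)-1-(tert-butyldimethylsilyloxy)prop-2-yn-1-yl]-3-(methoxymethoxy)-6-(trimethylsilyl)phenyl trifluoromethanesulfonate
Conditions: K2CO3 (0.2 equiv), MeOH/THF, 0 °C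
Reagents that add atoms: none
Why: catalytic methoxide cleaves the alkynyl C–Si bond far faster than the aryl C–Si bond, and without fluoride the silyl triflate does not fragment (the descriptor changes to R only because ethynyl ranks below aryl).

Step 13
Reactants: 20 the terminal alkyne; 8 the Weinreb amide
Product: 22 4-chloro-2-[(1R)-1-(tert-butyldimethylsilyloxy)-4-[3-chloro-5,8-dimethoxy-4-(methoxymethoxy)naphthalen-1-yl]-4-oxobut-2-yn-1-yl]-3-(methoxymethoxy)-6-(trimethylsilyl)phenyl trifluoromethanesulfonate, via lithium acetylide 21 (not isolated)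
Conditions: n-BuLi, THF, −78 °C; then 8, −78 to 0 °C
Reagents that add atoms: none
Why: Weinreb ketone synthesis with a lithium acetylide forms the C1′–C2′ bond without over-addition, deprotonation of the alkyne at −78 °C being faster than attack of n-BuLi on the triflate.

Step 14
Reactants: 22 the ynone
Product: 23 4-chloro-2-[(1R,2Z)-1-(tert-butyldimethylsilyloxy)-4-[3-chloro-5,8-dimethoxy-4-(methoxymethoxy)naphthalen-1-yl]-4-oxobut-2-en-1-yl]-3-(methoxymethoxy)-6-(trimethylsilyl)phenyl trifluoromethanesulfonate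
Conditions: H2 (1 atm), Pd/CaCO3 poisoned with Pb(OAc)2 (Lindlar catalyst), quinoline, EtOAc, 0 °C
Reagents that add atoms: none
Why: Lindlar semi-hydrogenation adds hydrogen syn to the alkyne and gives the cis-enone, the only geometry from which C1′ can reach C8a′; aryl chloride, triflate and silane are inert to the poisoned catalyst.

Step 15
Reactants: 23 the cis-enone
Product: 24 4-chloro-2-[(1R,2Z)-1-(tert-butyldimethylsilyloxy)-4-[3-chloro-4-(methoxymethoxy)-5,8-dioxo-5,8-dihydronaphthalen-1-yl]-4-oxobut-2-en-1-yl]-3-(methoxymethoxy)-6-(trimethylsilyl)phenyl trifluoromethanesulfonate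
Conditions: (NH4)2Ce(NO3)6, MeCN/H2O (4:1), 0 °C
Reagents that add atoms: water, O
Why: oxidative demethylation of a 1,4-dimethoxyarene by tetravalent cerium; only the dimethoxy ring can become a quinone, and the electron-poor lower arene is not oxidised in a short reaction at 0 °C.

Step 16
Reactants: 24 the 8-acyl-1,4-naphthoquinone with cis-enone tether to the silyl triflate
Product: 28 (1R,1′S,4′R)-bridged ketal carrying the upper C2=C3–C4=O enone and the lower C2′=C3′ alkene, via aryne 25 (not isolated), via benzoxete 26 (not isolated), via ortho-quinone methide 27 (not isolated)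
Conditions: CsF, MeCN (5 mM), 23 °C
Reagents that add atoms: none
Why: Proposed new method: fluoride attacks the C8′ silyl group and the aryl anion, which lies too far from any carbonyl to add to it, expels the C8a′ triflate to give the C8′–C8a′ aryne 25; the C1′ ketone, held by the cis-alkene tether, adds across it in a formal [2+2] (C1′–C8a′ and O–C8′) to give benzoxete 26, 4π electrocyclic opening gives ortho-quinone methide 27, and the peri C1 quinone carbonyl then adds as a heterodienophile (its oxygen to C1′, C1 to the quinone methide oxygen), which restores the arene. The closest known reactions are the intermolecular [2+2] of arynes with aldehydes or formamides to ortho-quinone methides and the [4+2] capture of these by a second carbonyl compound to 1,3-benzodioxins; an intramolecular ketone and a quinone carbonyl as the 2π partner have not been shown. The lower carbocycle closes 6-exo through the C1′–C8a′ bond of the [2+2], the five-membered ring closes 5-exo by bonding of the peri carbonyl oxygen to C1′, and the six-membered dioxin ring closes through the O–C1 bond as the second bond of the [4+2]. C1′ is set by approach of the peri carbonyl anti to the pseudoaxial C4′ silyloxy group, and C1 follows because the two new bonds can only form on the same face of the peri-fused five-membered ring. The tether fixes the regiochemistry of aryne capture (only C8a′ can reach C1′ in a six-membered ring); the cycloaddition must outrun aromatising loss of H-4′ from 27, which high dilution, the absence of added base and the peri placement of the carbonyl are meant to secure.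

Step 17
Reactants: 28 the bridged ketal
Product: 29 (1S,2R,3S,1′S,4′R)-2,3-epoxy ketone
Conditions: t-BuOOH, DBU, CH2Cl2, 0 °C
Reagents that add atoms: tert-butyl hydroperoxide, CC(C)(C)OO
Why: Weitz–Scheffer nucleophilic epoxidation of the enone, in which the hydroperoxide adds to C3 anti to the axial aryloxy oxygen on C1 and the lower arene behind it, setting C2 and C3, while the isolated C2′=C3′ alkene does not react.

Step 18
Reactants: 29 the epoxy ketone
Product: 30 (1S,2R,3S,1′S,2′R,3′S,4′S)-bis-epoxide with both phenols and the C4′ hydroxyl still protected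
Conditions: dimethyldioxirane, acetone/CH2Cl2, 0 °C
Reagents that add atoms: dimethyldioxirane, CC1(C)OO1
Why: electrophilic epoxidation of the only remaining alkene from the face anti to the C4′ silyloxy group and the C1′–C8 bond (syn to the small bridging oxygen), setting C2′ and C3′; the phenols stay protected so that the arenes are not oxidised.

Step 19
Reactants: 30 the protected bis-epoxide
Product: 31 (1S,2R,3S,1′S,2′R,3′S,4′S)-bis-epoxide diphenol retaining the C4′ silyl ether
Conditions: CF3CO2H/CH2Cl2 (1:10), 0 °C; then aqueous NaHCO3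
Reagents that add atoms: none
Why: acid-catalysed cleavage of the two aryl methoxymethyl acetals; the epoxy ketone and the oxirane flanked by C1′ and C4′ are poor substrates for opening by the weakly nucleophilic trifluoroacetate, and any silyl ether lost here converges in step 20.

Step 20
Reactants: 31 the diphenol silyl ether
Product: 32 the target, (1S,2R,3S,1′S,2′R,3′R,4′S)
Conditions: Bu4NF, AcOH, THF, 0 to 23 °C
Reagents that add atoms: none
Why: fluoride-mediated desilylation buffered with acetic acid, conditions that leave oxiranes, ketone and phenols untouched (C3′ becomes R only through the change in priorities).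

Compound list
1 | 5,8-dimethoxy-3,4-dihydronaphthalen-1(2H)-one (5,8-dimethoxy-1-tetralone) | COc1ccc(OC)c2c1CCCC2=O | starting material
2 | 2-bromo-5,8-dimethoxy-3,4-dihydronaphthalen-1(2H)-one (racemic) | COc1ccc(OC)c2c1CCC(Br)C2=O | intermediate
3 | 5,8-dimethoxynaphthalen-1-ol | COc1ccc(OC)c2c(O)cccc12 | intermediate
4 | 4-bromo-5,8-dimethoxynaphthalen-1-ol | COc1ccc(OC)c2c(O)ccc(Br)c12 | intermediate
5 | 4-bromo-2-chloro-5,8-dimethoxynaphthalen-1-ol | COc1ccc(OC)c2c(O)c(Cl)cc(Br)c12 | intermediate
6 | 4-bromo-2-chloro-5,8-dimethoxy-1-(methoxymethoxy)naphthalene | COCOc1c(Cl)cc(Br)c2c(OC)ccc(OC)c12 | intermediate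
7 | [3-chloro-5,8-dimethoxy-4-(methoxymethoxy)naphthalen-1-yl]lithium | [Li]c1cc(Cl)c(OCOC)c2c(OC)ccc(OC)c12 | intermediate
8 | 3-chloro-N,5,8-trimethoxy-4-(methoxymethoxy)-N-methylnaphthalene-1-carboxamide | CON(C)C(=O)c1cc(Cl)c(OCOC)c2c(OC)ccc(OC)c12 | intermediate
9 | 4-chlorobenzene-1,3-diol (4-chlororesorcinol) | Oc1ccc(Cl)c(O)c1 | starting material
10 | 4-bromo-6-chlorobenzene-1,3-diol | Oc1cc(O)c(Cl)cc1Br | intermediate
11 | 1-bromo-5-chloro-2,4-bis(trimethylsilyloxy)benzene | C[Si](C)(C)Oc1cc(O[Si](C)(C)C)c(Cl)cc1Br | intermediate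
12 | lithium 4-chloro-2-(trimethylsilyl)-5-(trimethylsilyloxy)phenolate | [Li]Oc1cc(O[Si](C)(C)C)c(Cl)cc1[Si](C)(C)C | intermediate
13 | 4-chloro-2-(trimethylsilyl)-5-(trimethylsilyloxy)phenyl trifluoromethanesulfonate | C[Si](C)(C)Oc1cc(OS(=O)(=O)C(F)(F)F)c([Si](C)(C)C)cc1Cl | intermediate
14 | 4-chloro-5-hydroxy-2-(trimethylsilyl)phenyl trifluoromethanesulfonate | Oc1cc(OS(=O)(=O)C(F)(F)F)c([Si](C)(C)C)cc1Cl | intermediate
15 | 4-chloro-2-formyl-3-hydroxy-6-(trimethylsilyl)phenyl trifluoromethanesulfonate | O=Cc1c(O)c(Cl)cc([Si](C)(C)C)c1OS(=O)(=O)C(F)(F)F | intermediate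
16 | 4-chloro-2-formyl-3-(methoxymethoxy)-6-(trimethylsilyl)phenyl trifluoromethanesulfonate | O=Cc1c(OCOC)c(Cl)cc([Si](C)(C)C)c1OS(=O)(=O)C(F)(F)F | intermediate
17 | ethynyltrimethylsilane | C#C[Si](C)(C)C | starting material
18 | 4-chloro-2-[(1S)-1-hydroxy-3-(trimethylsilyl)prop-2-yn-1-yl]-3-(methoxymethoxy)-6-(trimethylsilyl)phenyl trifluoromethanesulfonate | C[Si](C)(C)C#C[C@@H](O)c1c(OCOC)c(Cl)cc([Si](C)(C)C)c1OS(=O)(=O)C(F)(F)F | intermediate
19 | 4-chloro-2-[(1S)-1-(tert-butyldimethylsilyloxy)-3-(trimethylsilyl)prop-2-yn-1-yl]-3-(methoxymethoxy)-6-(trimethylsilyl)phenyl trifluoromethanesulfonate | C[Si](C)(C)C#C[C@@H](O[Si](C)(C)C(C)(C)C)c1c(OCOC)c(Cl)cc([Si](C)(C)C)c1OS(=O)(=O)C(F)(F)F | intermediate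
20 | 4-chloro-2-[(1R)-1-(tert-butyldimethylsilyloxy)prop-2-yn-1-yl]-3-(methoxymethoxy)-6-(trimethylsilyl)phenyl trifluoromethanesulfonate | C#C[C@@H](O[Si](C)(C)C(C)(C)C)c1c(OCOC)c(Cl)cc([Si](C)(C)C)c1OS(=O)(=O)C(F)(F)F | intermediate
21 | lithium acetylide of 20 (C-lithiated at the alkyne terminus, 1R) | [Li]C#C[C@@H](O[Si](C)(C)C(C)(C)C)c1c(OCOC)c(Cl)cc([Si](C)(C)C)c1OS(=O)(=O)C(F)(F)F | intermediate
22 | ynone: 4-chloro-2-[(1R)-1-(tert-butyldimethylsilyloxy)-4-[3-chloro-5,8-dimethoxy-4-(methoxymethoxy)naphthalen-1-yl]-4-oxobut-2-yn-1-yl]-3-(methoxymethoxy)-6-(trimethylsilyl)phenyl trifluoromethanesulfonate | COc1ccc(OC)c2c(OCOC)c(Cl)cc(C(=O)C#C[C@@H](O[Si](C)(C)C(C)(C)C)c3c(OCOC)c(Cl)cc([Si](C)(C)C)c3OS(=O)(=O)C(F)(F)F)c12 | intermediate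
23 | cis-enone: 4-chloro-2-[(1R,2Z)-1-(tert-butyldimethylsilyloxy)-4-[3-chloro-5,8-dimethoxy-4-(methoxymethoxy)naphthalen-1-yl]-4-oxobut-2-en-1-yl]-3-(methoxymethoxy)-6-(trimethylsilyl)phenyl trifluoromethanesulfonate | COc1ccc(OC)c2c(OCOC)c(Cl)cc(C(=O)/C=C\[C@@H](O[Si](C)(C)C(C)(C)C)c3c(OCOC)c(Cl)cc([Si](C)(C)C)c3OS(=O)(=O)C(F)(F)F)c12 | intermediate
24 | quinone: 4-chloro-2-[(1R,2Z)-1-(tert-butyldimethylsilyloxy)-4-[3-chloro-4-(methoxymethoxy)-5,8-dioxo-5,8-dihydronaphthalen-1-yl]-4-oxobut-2-en-1-yl]-3-(methoxymethoxy)-6-(trimethylsilyl)phenyl trifluoromethanesulfonate | O=C1C=CC(=O)c2c1c(OCOC)c(Cl)cc2C(=O)/C=C\[C@@H](O[Si](C)(C)C(C)(C)C)c1c(OCOC)c(Cl)cc([Si](C)(C)C)c1OS(=O)(=O)C(F)(F)F | intermediate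
25 | aryne: 24 without the silyl and triflate groups, C8′≡C8a′ (4′R, 2′Z) | O=C1C=CC(=O)c2c1c(OCOC)c(Cl)cc2C(=O)/C=C\[C@@H](O[Si](C)(C)C(C)(C)C)C1=C(OCOC)C(Cl)=CC#C1 | intermediate
26 | benzoxete: four-membered ring C1′–O–C8′–C8a′, C1′ also bonded to C8 and C2′, lower carbocycle closed (4′R; C1′ not defined, it is lost on ring opening) | O=C1C=CC(=O)c2c1c(OCOC)c(Cl)cc2C13Oc4cc(Cl)c(OCOC)c(c41)[C@H](O[Si](C)(C)C(C)(C)C)C=C3 | intermediate
27 | ortho-quinone methide: O=C8′–C8a′=C1′, C1′ bonded to C8 of the naphthoquinone and to C2′ (4′R) | O=C1C=CC(=O)c2c1c(OCOC)c(Cl)cc2C1=C3C(=O)C=C(Cl)C(OCOC)=C3[C@H](O[Si](C)(C)C(C)(C)C)C=C1 | intermediate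
28 | (1R,1′S,4′R)-bridged ketal: skeleton of 32 with C2=C3 and C2′=C3′ double bonds in place of the oxiranes, 5-O- and 5′-O-methoxymethyl, 4′-O-tert-butyldimethylsilyl | O=C1c2c(OCOC)c(Cl)cc3c2[C@@]2(Oc4cc(Cl)c(OCOC)c5c4[C@]3(O2)C=C[C@H]5O[Si](C)(C)C(C)(C)C)C=C1 | intermediate
29 | (1S,2R,3S,1′S,4′R)-2,3-epoxy ketone: 28 with the upper oxirane anti to the C1–O–C8′ oxygen | O=C1c2c(OCOC)c(Cl)cc3c2[C@@]2(Oc4cc(Cl)c(OCOC)c5c4[C@]3(O2)C=C[C@H]5O[Si](C)(C)C(C)(C)C)[C@@H]2O[C@H]12 | intermediate
30 | (1S,2R,3S,1′S,2′R,3′S,4′S)-bis-epoxide: 32 as its 5,5′-bis(methoxymethyl) ether and 4′-tert-butyldimethylsilyl ether | O=C1c2c(OCOC)c(Cl)cc3c2[C@@]2(Oc4cc(Cl)c(OCOC)c5c4[C@]3(O2)[C@@H]2O[C@@H]2[C@H]5O[Si](C)(C)C(C)(C)C)[C@@H]2O[C@H]12 | intermediate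
31 | (1S,2R,3S,1′S,2′R,3′S,4′S)-bis-epoxide diphenol: 32 as its 4′-tert-butyldimethylsilyl ether | O=C1c2c(O)c(Cl)cc3c2[C@@]2(Oc4cc(Cl)c(O)c5c4[C@]3(O2)[C@@H]2O[C@@H]2[C@H]5O[Si](C)(C)C(C)(C)C)[C@@H]2O[C@H]12 | intermediate
32 | CNP0289684.3, (1S,2R,3S,1′S,2′R,3′R,4′S): 6,6′-dichloro-5,5′,4′-trihydroxy bis-epoxy bridged ketal with C4 ketone | O=C1c2c(O)c(Cl)cc3c2[C@@]2(Oc4cc(Cl)c(O)c5c4[C@]3(O2)[C@@H]2O[C@@H]2[C@H]5O)[C@@H]2O[C@H]12 | target

Total step count: 20. Longest linear sequence: 15 steps (9 to 32 through steps 6–20); the upper arene 8 takes 5 steps.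

Steps most likely to fail

1. Step 16 (proposed new method). The aryne may be consumed by intermolecular or fluoride-derived pathways before the C1′ ketone adds, or quinone methide 27 may lose H-4′ and aromatise to a binaphthyl before the peri carbonyl closes the ketal. The fallback uses known reaction types only and never forms a quinone methide; it sets out from cis-enone 23 and uses the C8a′ triflate as a cross-coupling handle. Nickel-catalysed reductive 1,2-addition of the aryl triflate to the C1′ ketone (NiBr2(dme), 2,2′-bipyridine, Zn, DMA, zerovalent nickel as the active species) should close the carbocycle and give the tertiary carbinol F1, of which the epimer with hydroxyl trans to the C4′ silyloxy group is carried on. Oxidation with (NH4)2Ce(NO3)6 should then give the hydroxy quinone F2, in equilibrium with its five-membered hemiketal at C1. ICl should replace the C8′ silyl group, which is para to the methoxymethoxy group, by iodine to give the aryl iodide F3. Copper-catalysed intramolecular C–O coupling of the hemiketal hydroxyl with the aryl iodide (CuI, 1,10-phenanthroline, Cs2CO3, toluene, 90 °C) closes the dioxin ring and returns to the route at 28.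

2. Step 14. Over-reduction of the enone, or cis-to-trans isomerisation on the catalyst, would give material that cannot cyclise. The fallback sets out from ynone 22: Luche reduction (NaBH4, CeCl3·7H2O, MeOH, −40 °C) should give the propargylic alcohol F4 as a mixture of C1′ epimers. Semi-hydrogenation of this ynol over the same poisoned palladium catalyst, a more forgiving substrate, should give the cis-allylic alcohol F5. Oxidation with Dess–Martin periodinane buffered with NaHCO3 restores the ketone and returns to the route at 23.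

3. Step 19. Acid may open an oxirane or ionise the molecule at C4′ or C1′ while the acetals are cleaved. The fallback sets out from 30: silyl-transfer deacetalisation with Et3SiOTf and 2,2′-bipyridyl (CH2Cl2, 0 °C), which runs under weakly basic conditions, should convert both aryl methoxymethyl ethers into triethylsilyl ethers and give the tris(silyl) ether F6. Buffered Bu4NF/AcOH (the conditions of step 20) then removes all three silyl groups and returns to the route at 32.

Further compounds
F1 | step 16 | tertiary carbinol from closure of C8a′–C1′ on 23: C1′ hydroxyl trans to the C4′ silyloxy group, C8′ trimethylsilyl retained, upper ring still 1,4-dimethoxy | COc1ccc(OC)c2c(OCOC)c(Cl)cc([C@@]3(O)C=C[C@@H](O[Si](C)(C)C(C)(C)C)c4c(OCOC)c(Cl)cc([Si](C)(C)C)c43)c12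
F2 | step 16 | hydroxy quinone: F1 with the upper ring oxidised to the 1,4-naphthoquinone (open form of the C1 hemiketal) | O=C1C=CC(=O)c2c1c(OCOC)c(Cl)cc2[C@@]1(O)C=C[C@@H](O[Si](C)(C)C(C)(C)C)c2c(OCOC)c(Cl)cc([Si](C)(C)C)c21
F3 | step 16 | aryl iodide: F2 with iodine in place of the C8′ trimethylsilyl group | O=C1C=CC(=O)c2c1c(OCOC)c(Cl)cc2[C@@]1(O)C=C[C@@H](O[Si](C)(C)C(C)(C)C)c2c(OCOC)c(Cl)cc(I)c21
F4 | step 14 | propargylic alcohol: 22 with the C1′ ketone reduced to the carbinol (both C1′ epimers, 4′R) | COc1ccc(OC)c2c(OCOC)c(Cl)cc(C(O)C#C[C@@H](O[Si](C)(C)C(C)(C)C)c3c(OCOC)c(Cl)cc([Si](C)(C)C)c3OS(=O)(=O)C(F)(F)F)c12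
F5 | step 14 | cis-allylic alcohol: F4 with the alkyne reduced to the Z-alkene (both C1′ epimers, 4′R) | COc1ccc(OC)c2c(OCOC)c(Cl)cc(C(O)/C=C\[C@@H](O[Si](C)(C)C(C)(C)C)c3c(OCOC)c(Cl)cc([Si](C)(C)C)c3OS(=O)(=O)C(F)(F)F)c12
F6 | step 19 | tris(silyl) ether: 32 as its 5,5′-bis(triethylsilyl) ether and 4′-tert-butyldimethylsilyl ether | O=C1c2c(O[Si](CC)(CC)CC)c(Cl)cc3c2[C@@]2(Oc4cc(Cl)c(O[Si](CC)(CC)CC)c5c4[C@]3(O2)[C@@H]2O[C@@H]2[C@H]5O[Si](C)(C)C(C)(C)C)[C@@H]2O[C@H]12
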